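**Plan**

1. Retrosynthesis: the two silyl groups on the glycerol unit go last; C11–H is traced back to C11–CO2H; the C9–C11 bond is cut by a retro-Ireland–Claisen shift, which moves the alkene from C1=C10 to C9=C10 and puts an ester oxygen on C1; that ester splits into a bicyclic allylic alcohol and a glyceryl half-ester of (R)-3-methyladipic acid.
2. The allylic alcohol is cut at C1–C10 (alkenyl triflate plus aldehyde), C9–C20 (enolate methylation) and C3–C4 (conjugate addition) back to (R)-pulegone; the half-ester goes back to (R)-citronellic acid by cleavage of its C6=C7 alkene.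
3. Forward: ring B is the pulegone ring, ring A is closed at C1–C10, the side chain is tied to the C1 oxygen as an ester and then shifted to C9, the lent carboxyl is removed, the glycerol is unmasked.
4. Enabling feature: the trisubstituted C1=C10 alkene of ring A lies next to the quaternary C9 of ring B, so C11–C9–C10=C1 becomes a γ,δ-unsaturated acid retron once a carboxyl is lent to C11; C6 of citronellic acid is that carboxyl.
5. Stereochemistry: C8 from pulegone (its ring, methyl and isopropylidene map onto ring B, C17 and C4/C18/C19); C5 by equilibration trans to the C8 methyl; C1 by CBS reduction; C9 by 1,3-chirality transfer from C1; C13 from C3 of citronellic acid.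

Key step: step 12

Remark: halimane numbering is used (ring A = C1–C5, C10; ring B = C5–C10; C17 on C8, C18/C19 on C4, C20 on C9; side chain C11–C15, C16 on C13); the target is read as 5S,8R,9R,13R, with H-5, C17 and C11 on one face of the bicycle and C20 on the other.

**Route**

Step 1
Reactants: 1 glycerol
Product: 2 1,3-bis(tert-butyldimethylsilyloxy)propan-2-ol
Conditions: TBSCl (2.05 equiv), imidazole, CH2Cl2, 0 °C → rt
Reagents that add atoms: tert-butyldimethylsilyl chloride, CC(C)(C)[Si](C)(C)Cl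
Why: Selective silyl ether formation, the two primary hydroxyls reacting much faster than the secondary one, which stays free for the ester.

Step 2
Reactants: 3 (R)-citronellic acid; 2 1,3-bis(tert-butyldimethylsilyloxy)propan-2-ol
Product: 4 1,3-bis(tert-butyldimethylsilyloxy)propan-2-yl (3R)-3,7-dimethyloct-6-enoate
Conditions: DCC, DMAP (cat.), CH2Cl2, 0 °C → rt
Reagents that add atoms: none
Why: Steglich esterification of a secondary alcohol with an unhindered acid; the stereocentre (later C13) is β to the carbonyl and is not touched.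

Step 3
Reactants: 4 1,3-bis(tert-butyldimethylsilyloxy)propan-2-yl (3R)-3,7-dimethyloct-6-enoate
Product: 6 (4R)-6-{[1,3-bis(tert-butyldimethylsilyloxy)propan-2-yl]oxy}-4-methyl-6-oxohexanoic acid, via aldehyde 5 (not isolated)
Conditions: O3, CH2Cl2, −78 °C; Me2S, −78 °C → rt; then NaClO2, NaH2PO4, 2-methyl-2-butene, t-BuOH/H2O, rt
Reagents that add atoms: ozone, [O-][O+]=O; sodium chlorite, [Na+].[O-]Cl=O
Why: Ozonolysis cleaves the only alkene and Pinnick oxidation of the crude aldehyde should give the acid without harm to the silyl ethers or the ester, turning C6 of citronellic acid into the carboxyl that is lent to C11.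

Step 4
Reactants: 7 (R)-(+)-pulegone; 8 [2-(1,3-dioxolan-2-yl)ethyl]magnesium bromide
Product: 10 (2S,5R)-2-[4-(1,3-dioxolan-2-yl)-2-methylbutan-2-yl]-5-methylcyclohexan-1-one, via cis-ketone 9 (not isolated)
Conditions: 8 (1.3 equiv), CuBr·SMe2 (10 mol %), THF, −30 → 0 °C; aq NH4Cl; then KOH, EtOH, reflux
Reagents that add atoms: none
Why: Copper-catalysed 1,4-addition of a Grignard reagent to the β,β-disubstituted enone, a reaction type well known for pulegone, creates the quaternary C4, and base equilibration of the α-centre should favour the trans-diequatorial ketone (residual cis epimer removed by chromatography), which sets C5 relative to the pulegone-derived C8.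

Step 5
Reactants: 10 (2S,5R)-2-[4-(1,3-dioxolan-2-yl)-2-methylbutan-2-yl]-5-methylcyclohexan-1-one
Product: 11 (2S,3R,6S)-6-[4-(1,3-dioxolan-2-yl)-2-methylbutan-2-yl]-2,3-dimethylcyclohexan-1-one
Conditions: LiN(i-Pr)2, THF, −78 °C; MeI, −78 → 0 °C
Reagents that add atoms: iodomethane, CI
Why: Kinetic enolate alkylation, in which the base takes a proton from the C9 methylene and not from the hindered C5 methine and MeI should enter trans to the C8 methyl; the C9 configuration is of no consequence because C9 becomes sp2 in step 6.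

Step 6
Reactants: 11 (2S,3R,6S)-6-[4-(1,3-dioxolan-2-yl)-2-methylbutan-2-yl]-2,3-dimethylcyclohexan-1-one
Product: 12 (3R,6S)-6-[4-(1,3-dioxolan-2-yl)-2-methylbutan-2-yl]-2,3-dimethylcyclohex-1-en-1-yl trifluoromethanesulfonate
Conditions: KN(SiMe3)2, THF, −78 → 0 °C; PhNTf2, −78 °C → rt
Reagents that add atoms: N-phenylbis(trifluoromethanesulfonimide), O=S(=O)(N(c1ccccc1)S(=O)(=O)C(F)(F)F)C(F)(F)F
Why: Enol triflate formation from the potassium enolate, where the C9 methine is the more accessible α-hydrogen and the C9=C10 enolate avoids allylic strain between the enolate oxygen and the tertiary alkyl group on C5, so the tetrasubstituted C9=C10 triflate should form with C5 untouched.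

Step 7
Reactants: 12 (3R,6S)-6-[4-(1,3-dioxolan-2-yl)-2-methylbutan-2-yl]-2,3-dimethylcyclohex-1-en-1-yl trifluoromethanesulfonate
Product: 13 (3R,6S)-2,3-dimethyl-6-(2-methyl-5-oxopentan-2-yl)cyclohex-1-en-1-yl trifluoromethanesulfonate
Conditions: 1 M HCl, THF, rt
Reagents that add atoms: water, O
Why: Acid-catalysed acetal hydrolysis frees the C1 aldehyde, and enol triflates tolerate dilute aqueous acid.

Step 8
Reactants: 13 (3R,6S)-2,3-dimethyl-6-(2-methyl-5-oxopentan-2-yl)cyclohex-1-en-1-yl trifluoromethanesulfonate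
Product: 14 (4aS,7R)-4,4,7,8-tetramethyl-1,2,3,4,4a,5,6,7-octahydronaphthalen-1-ol (both C1 epimers)
Conditions: CrCl2 (6 equiv), NiCl2 (5 mol %), DMF, rt → 50 °C, 0.01 M
Reagents that add atoms: none
Why: Intramolecular Nozaki–Hiyama–Kishi reaction, in which zerovalent nickel inserts into the C10–OTf bond, transmetalation gives an alkenyl species of trivalent chromium that adds to the C1 aldehyde and closes ring A as a six-membered ring; both C1 epimers are carried on.

Step 9
Reactants: 14 (4aS,7R)-4,4,7,8-tetramethyl-1,2,3,4,4a,5,6,7-octahydronaphthalen-1-ol (both C1 epimers)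
Product: 15 (4aS,7R)-4,4,7,8-tetramethyl-3,4,4a,5,6,7-hexahydronaphthalen-1(2H)-one
Conditions: Dess–Martin periodinane, CH2Cl2, rt
Reagents that add atoms: none
Why: Dess–Martin oxidation of the allylic alcohol merges the two epimers in one enone under non-basic conditions that leave the γ-centre C8 untouched.

Step 10
Reactants: 15 (4aS,7R)-4,4,7,8-tetramethyl-3,4,4a,5,6,7-hexahydronaphthalen-1(2H)-one
Product: 16 (1S,4aS,7R)-4,4,7,8-tetramethyl-1,2,3,4,4a,5,6,7-octahydronaphthalen-1-ol
Conditions: (R)-2-methyl-CBS-oxazaborolidine (0.5 equiv), BH3·SMe2, THF, −30 °C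
Reagents that add atoms: none
Why: Corey–Bakshi–Shibata reduction, in which the fully substituted alkenyl carbon C10 acts as the large group and C2 as the small one, so the (R)-catalyst should give the (1S)-alcohol with the hydroxyl on the face of H-5 and C17 by reagent control.

Step 11
Reactants: 16 (1S,4aS,7R)-4,4,7,8-tetramethyl-1,2,3,4,4a,5,6,7-octahydronaphthalen-1-ol; 6 (4R)-6-{[1,3-bis(tert-butyldimethylsilyloxy)propan-2-yl]oxy}-4-methyl-6-oxohexanoic acid
Product: 17 1-[1,3-bis(tert-butyldimethylsilyloxy)propan-2-yl] 6-[(1S,4aS,7R)-4,4,7,8-tetramethyl-1,2,3,4,4a,5,6,7-octahydronaphthalen-1-yl] (3R)-3-methylhexanedioate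
Conditions: DCC, DMAP (cat.), CH2Cl2, 0 °C → rt
Reagents that add atoms: none
Why: Steglich esterification forms the acyl–oxygen bond with retention at C1 and ties the two halves together through the C1 oxygen, the temporary tether for step 12.

Step 12
Reactants: 17 1-[1,3-bis(tert-butyldimethylsilyloxy)propan-2-yl] 6-[(1S,4aS,7R)-4,4,7,8-tetramethyl-1,2,3,4,4a,5,6,7-octahydronaphthalen-1-yl] (3R)-3-methylhexanedioate
Product: 20 (4R)-6-{[1,3-bis(tert-butyldimethylsilyloxy)propan-2-yl]oxy}-4-methyl-6-oxo-2-[(1S,2R,4aS)-1,2,5,5-tetramethyl-1,2,3,4,4a,5,6,7-octahydronaphthalen-1-yl]hexanoic acid (both C11 epimers; the quaternary carbon has the spatial arrangement of the target), via bis(ketene silyl acetal) 18 (not isolated), via trimethylsilyl ester 19 (not isolated)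
Conditions: Me3SiCl/Et3N (6 equiv), THF, −78 °C; LiN(i-Pr)2 (3 equiv) added slowly; −78 °C → rt, then 60 °C; AcOH/H2O/THF, rt
Reagents that add atoms: none
Why: Excess base in the presence of Me3SiCl turns both esters into ketene silyl acetals before they can attack each other, and only the one on the C1 oxygen has an allyl partner, so on warming it undergoes the Ireland–Claisen [3,3]-sigmatropic shift through a six-membered cyclic transition state in which O–C1 breaks, C11–C9 forms and the alkene moves from C9=C10 to C1=C10. The closest known reaction type is the ester enolate Claisen rearrangement of 2-alkylidenecycloalkyl esters to quaternary carbons. No ring is closed in the product, the only cyclic array being the pericyclic transition state. C9 is set by suprafacial 1,3-chirality transfer from the C1 carbinol centre, the chain being delivered to the face that carried the C1–O bond, which is the face of H-5 and C17, while C11 forms as a mixture that step 13 erases. The step needs site selectivity between two esters, secured because the bystander ketene acetal can only revert to the glyceryl ester on acidic work-up and C13 is β to that carbonyl and cannot epimerise, and it needs delivery to the more hindered face of C9, next to the C8 methyl, which the intramolecular tether enforces and an external reagent would not. The position of the new alkene is fixed by the concerted shift, so no isomer with the alkene at C5=C10 can arise.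

Step 13
Reactants: 20 (4R)-6-{[1,3-bis(tert-butyldimethylsilyloxy)propan-2-yl]oxy}-4-methyl-6-oxo-2-[(1S,2R,4aS)-1,2,5,5-tetramethyl-1,2,3,4,4a,5,6,7-octahydronaphthalen-1-yl]hexanoic acid (both C11 epimers)
Product: 22 1,3-bis(tert-butyldimethylsilyloxy)propan-2-yl (3R)-3-methyl-5-[(1R,2R,4aS)-1,2,5,5-tetramethyl-1,2,3,4,4a,5,6,7-octahydronaphthalen-1-yl]pentanoate, via Barton ester 21 (not isolated)
Conditions: N-hydroxypyridine-2-thione, DCC, DMAP (cat.), CH2Cl2, dark, 0 °C → rt; then t-BuSH (20 equiv), hν (tungsten lamp), 10 °C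
Reagents that add atoms: none
Why: Barton reductive decarboxylation, in which the thiohydroxamate ester fragments under light to CO2 and the secondary C11 radical, and the large excess of thiol should reduce that radical before it can attack the C1=C10 alkene, so the lent carboxyl leaves and both C11 epimers converge on one compound.

Step 14
Reactants: 22 1,3-bis(tert-butyldimethylsilyloxy)propan-2-yl (3R)-3-methyl-5-[(1R,2R,4aS)-1,2,5,5-tetramethyl-1,2,3,4,4a,5,6,7-octahydronaphthalen-1-yl]pentanoate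
Product: 23 1,3-dihydroxypropan-2-yl (3R)-3-methyl-5-[(1R,2R,4aS)-1,2,5,5-tetramethyl-1,2,3,4,4a,5,6,7-octahydronaphthalen-1-yl]pentanoate (CNP0174907.2)
Conditions: HF·pyridine, pyridine, THF, 0 °C; purification on boric-acid-treated silica
Reagents that add atoms: none
Why: Fluoride cleavage of the two primary silyl ethers under buffered, weakly acidic conditions at low temperature, chosen to keep the 2-monoacylglycerol from 2→1 acyl migration.

**Compound list**

1 | glycerol (propane-1,2,3-triol) | OCC(O)CO | starting material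
2 | 1,3-bis(tert-butyldimethylsilyloxy)propan-2-ol | OC(CO[Si](C)(C)C(C)(C)C)CO[Si](C)(C)C(C)(C)C | intermediate
3 | (R)-citronellic acid, (3R)-3,7-dimethyloct-6-enoic acid | C[C@H](CCC=C(C)C)CC(=O)O | starting material
4 | 1,3-bis(tert-butyldimethylsilyloxy)propan-2-yl (3R)-3,7-dimethyloct-6-enoate | C[C@H](CCC=C(C)C)CC(=O)OC(CO[Si](C)(C)C(C)(C)C)CO[Si](C)(C)C(C)(C)C | intermediate
5 | 1,3-bis(tert-butyldimethylsilyloxy)propan-2-yl (3R)-3-methyl-6-oxohexanoate | C[C@H](CCC=O)CC(=O)OC(CO[Si](C)(C)C(C)(C)C)CO[Si](C)(C)C(C)(C)C | intermediate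
6 | (4R)-6-{[1,3-bis(tert-butyldimethylsilyloxy)propan-2-yl]oxy}-4-methyl-6-oxohexanoic acid | C[C@H](CCC(=O)O)CC(=O)OC(CO[Si](C)(C)C(C)(C)C)CO[Si](C)(C)C(C)(C)C | intermediate
7 | (R)-(+)-pulegone, (5R)-5-methyl-2-(propan-2-ylidene)cyclohexan-1-one | C[C@@H]1CCC(=C(C)C)C(=O)C1 | starting material
8 | [2-(1,3-dioxolan-2-yl)ethyl]magnesium bromide (THF solution) | Br[Mg]CCC1OCCO1 | starting material
9 | (2R,5R)-2-[4-(1,3-dioxolan-2-yl)-2-methylbutan-2-yl]-5-methylcyclohexan-1-one (cis) | C[C@@H]1CC[C@H](C(C)(C)CCC2OCCO2)C(=O)C1 | intermediate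
10 | (2S,5R)-2-[4-(1,3-dioxolan-2-yl)-2-methylbutan-2-yl]-5-methylcyclohexan-1-one (trans) | C[C@@H]1CC[C@@H](C(C)(C)CCC2OCCO2)C(=O)C1 | intermediate
11 | (2S,3R,6S)-6-[4-(1,3-dioxolan-2-yl)-2-methylbutan-2-yl]-2,3-dimethylcyclohexan-1-one | C[C@@H]1CC[C@@H](C(C)(C)CCC2OCCO2)C(=O)[C@H]1C | intermediate
12 | (3R,6S)-6-[4-(1,3-dioxolan-2-yl)-2-methylbutan-2-yl]-2,3-dimethylcyclohex-1-en-1-yl trifluoromethanesulfonate | C[C@@H]1CC[C@@H](C(C)(C)CCC2OCCO2)C(OS(=O)(=O)C(F)(F)F)=C1C | intermediate
13 | (3R,6S)-2,3-dimethyl-6-(2-methyl-5-oxopentan-2-yl)cyclohex-1-en-1-yl trifluoromethanesulfonate | C[C@@H]1CC[C@@H](C(C)(C)CCC=O)C(OS(=O)(=O)C(F)(F)F)=C1C | intermediate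
14 | (4aS,7R)-4,4,7,8-tetramethyl-1,2,3,4,4a,5,6,7-octahydronaphthalen-1-ol, both C1 epimers | CC1=C2C(O)CCC(C)(C)[C@@H]2CC[C@H]1C | intermediate
15 | (4aS,7R)-4,4,7,8-tetramethyl-3,4,4a,5,6,7-hexahydronaphthalen-1(2H)-one | CC1=C2C(=O)CCC(C)(C)[C@@H]2CC[C@H]1C | intermediate
16 | (1S,4aS,7R)-4,4,7,8-tetramethyl-1,2,3,4,4a,5,6,7-octahydronaphthalen-1-ol | CC1=C2[C@@H](O)CCC(C)(C)[C@@H]2CC[C@H]1C | intermediate
17 | 1-[1,3-bis(tert-butyldimethylsilyloxy)propan-2-yl] 6-[(1S,4aS,7R)-4,4,7,8-tetramethyl-1,2,3,4,4a,5,6,7-octahydronaphthalen-1-yl] (3R)-3-methylhexanedioate | CC1=C2[C@@H](OC(=O)CC[C@@H](C)CC(=O)OC(CO[Si](C)(C)C(C)(C)C)CO[Si](C)(C)C(C)(C)C)CCC(C)(C)[C@@H]2CC[C@H]1C | intermediate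
18 | bis(trimethylsilyl ketene acetal) of 17 (C11=C and C14=C15 enol silanes, geometry not defined) | CC1=C2[C@@H](OC(O[Si](C)(C)C)=CC[C@@H](C)C=C(O[Si](C)(C)C)OC(CO[Si](C)(C)C(C)(C)C)CO[Si](C)(C)C(C)(C)C)CCC(C)(C)[C@@H]2CC[C@H]1C | intermediate
19 | trimethylsilyl ester of 20 that still holds the C14=C15 ketene silyl acetal | C[C@H](CC(C(=O)O[Si](C)(C)C)[C@@]1(C)C2=CCCC(C)(C)[C@@H]2CC[C@H]1C)C=C(O[Si](C)(C)C)OC(CO[Si](C)(C)C(C)(C)C)CO[Si](C)(C)C(C)(C)C | intermediate
20 | (4R)-6-{[1,3-bis(tert-butyldimethylsilyloxy)propan-2-yl]oxy}-4-methyl-6-oxo-2-[(1S,2R,4aS)-1,2,5,5-tetramethyl-1,2,3,4,4a,5,6,7-octahydronaphthalen-1-yl]hexanoic acid, both C11 epimers | C[C@H](CC(C(=O)O)[C@@]1(C)C2=CCCC(C)(C)[C@@H]2CC[C@H]1C)CC(=O)OC(CO[Si](C)(C)C(C)(C)C)CO[Si](C)(C)C(C)(C)C | intermediate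
21 | 2-thioxopyridin-1(2H)-yl ester of 20 (Barton ester) | C[C@H](CC(C(=O)ON3C=CC=CC3=S)[C@@]1(C)C2=CCCC(C)(C)[C@@H]2CC[C@H]1C)CC(=O)OC(CO[Si](C)(C)C(C)(C)C)CO[Si](C)(C)C(C)(C)C | intermediate
22 | 1,3-bis(tert-butyldimethylsilyloxy)propan-2-yl (3R)-3-methyl-5-[(1R,2R,4aS)-1,2,5,5-tetramethyl-1,2,3,4,4a,5,6,7-octahydronaphthalen-1-yl]pentanoate | C[C@H](CC[C@@]1(C)C2=CCCC(C)(C)[C@@H]2CC[C@H]1C)CC(=O)OC(CO[Si](C)(C)C(C)(C)C)CO[Si](C)(C)C(C)(C)C | intermediate
23 | 1,3-dihydroxypropan-2-yl (3R)-3-methyl-5-[(1R,2R,4aS)-1,2,5,5-tetramethyl-1,2,3,4,4a,5,6,7-octahydronaphthalen-1-yl]pentanoate | C[C@H](CC[C@@]1(C)C2=CCCC(C)(C)[C@@H]2CC[C@H]1C)CC(=O)OC(CO)CO | target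

**Step count and weak points**

Total: 14 steps. Longest linear sequence: 11 steps (steps 4 to 14, from (R)-pulegone).

Step 12 (key step). Process at risk: before O-silylation the C11 enolate can acylate the glyceryl ester carbonyl C15, or the C14 enolate the allylic ester carbonyl, in a Dieckmann-type closure of a five-membered ring. A slow shift at the crowded C9 terminus also leaves time for loss of the allylic alkoxide with ketene formation. Fallback: C15 is carried as a silyl ether, so the rearrangement substrate holds a single ester; it sets out from alcohol 16 and comes back at 22. (R)-Citronellol F1 is silylated (TBSCl, imidazole) to its tert-butyldimethylsilyl ether F2. Ozonolysis with Me2S work-up gives (4R)-6-(tert-butyldimethylsilyloxy)-4-methylhexanal F3, and NaClO2 oxidation gives (4R)-6-(tert-butyldimethylsilyloxy)-4-methylhexanoic acid F4. DCC/DMAP esterification with 16 gives the allylic ester F5. With LiN(i-Pr)2 (1.2 equiv) and Me3SiCl this passes through the ketene silyl acetal F6 and the rearranged trimethylsilyl ester F7 to the C11 carboxylic acid F8. Barton decarboxylation through the thiohydroxamate ester F9 gives the C15 silyl ether F10. Bu4NF then gives the primary alcohol F11, and TEMPO/PhI(OAc)2 in MeCN/H2O gives the C15 carboxylic acid F12. DCC/DMAP esterification of F12 with 2 gives 22.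

Step 13. Process at risk: the C11 radical is homoallylic to C1=C10 and can close onto C10 (3-exo) and reopen to the tertiary C9 radical, which would shift the alkenyl carbon to C11 and enlarge ring B, if hydrogen transfer from the thiol is not fast enough. Sluggish acylation of the thiohydroxamic acid by the neopentyl-type acid is a second weak point. Fallback without a free radical, from 20 back to 22: EtSH, DCC and DMAP convert 20 into the S-ethyl thioester F13. Fukuyama reduction (Et3SiH, palladium on carbon (Pd/C), acetone) gives the C11 aldehyde F14. Tsuji–Wilkinson decarbonylation with RhCl(PPh3)3 (1 equiv, toluene, reflux) replaces the formyl group by hydrogen and gives 22.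

Step 6. Process at risk: proton removal at the C5 methine instead of the C9 methine, leading to the wrong enol triflate, or reversible enolisation that epimerises C5. Fallback with regiochemistry enforced by structure, from 10 back to 12 (11 is bypassed): the kinetic enolate of 10 (LiN(i-Pr)2, THF, −78 °C) is trapped with Eschenmoser's salt to give the Mannich base F15. MeI gives the methiodide F16, and NaHCO3 eliminates trimethylamine to the α-methylene ketone F17; a methylene group can only arise at C9. Conjugate reduction with LiBH(s-Bu)3 at −78 °C delivers the C9=C10 enolate regiospecifically, and PhNTf2 traps it as 12.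

**Further compounds**

F1 | step 12 | (R)-citronellol | C[C@H](CCC=C(C)C)CCO
F2 | step 12 | tert-butyldimethylsilyl ether of (R)-citronellol | C[C@H](CCC=C(C)C)CCO[Si](C)(C)C(C)(C)C
F3 | step 12 | (4R)-6-(tert-butyldimethylsilyloxy)-4-methylhexanal | C[C@H](CCC=O)CCO[Si](C)(C)C(C)(C)C
F4 | step 12 | (4R)-6-(tert-butyldimethylsilyloxy)-4-methylhexanoic acid | C[C@H](CCC(=O)O)CCO[Si](C)(C)C(C)(C)C
F5 | step 12 | (1S,4aS,7R)-4,4,7,8-tetramethyl-1,2,3,4,4a,5,6,7-octahydronaphthalen-1-yl (4R)-6-(tert-butyldimethylsilyloxy)-4-methylhexanoate | CC1=C2[C@@H](OC(=O)CC[C@@H](C)CCO[Si](C)(C)C(C)(C)C)CCC(C)(C)[C@@H]2CC[C@H]1C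
F6 | step 12 | trimethylsilyl ketene acetal of F5 | CC1=C2[C@@H](OC(O[Si](C)(C)C)=CC[C@@H](C)CCO[Si](C)(C)C(C)(C)C)CCC(C)(C)[C@@H]2CC[C@H]1C
F7 | step 12 | trimethylsilyl ester of F8 | C[C@H](CC(C(=O)O[Si](C)(C)C)[C@@]1(C)C2=CCCC(C)(C)[C@@H]2CC[C@H]1C)CCO[Si](C)(C)C(C)(C)C
F8 | step 12 | (4R)-6-(tert-butyldimethylsilyloxy)-4-methyl-2-[(1S,2R,4aS)-1,2,5,5-tetramethyl-1,2,3,4,4a,5,6,7-octahydronaphthalen-1-yl]hexanoic acid, both C11 epimers | C[C@H](CC(C(=O)O)[C@@]1(C)C2=CCCC(C)(C)[C@@H]2CC[C@H]1C)CCO[Si](C)(C)C(C)(C)C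
F9 | step 12 | 2-thioxopyridin-1(2H)-yl ester of F8 | C[C@H](CC(C(=O)ON3C=CC=CC3=S)[C@@]1(C)C2=CCCC(C)(C)[C@@H]2CC[C@H]1C)CCO[Si](C)(C)C(C)(C)C
F10 | step 12 | tert-butyldimethylsilyl ether of (3R)-3-methyl-5-[(1R,2R,4aS)-1,2,5,5-tetramethyl-1,2,3,4,4a,5,6,7-octahydronaphthalen-1-yl]pentan-1-ol | C[C@H](CC[C@@]1(C)C2=CCCC(C)(C)[C@@H]2CC[C@H]1C)CCO[Si](C)(C)C(C)(C)C
F11 | step 12 | (3R)-3-methyl-5-[(1R,2R,4aS)-1,2,5,5-tetramethyl-1,2,3,4,4a,5,6,7-octahydronaphthalen-1-yl]pentan-1-ol | C[C@H](CC[C@@]1(C)C2=CCCC(C)(C)[C@@H]2CC[C@H]1C)CCO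
F12 | step 12 | (3R)-3-methyl-5-[(1R,2R,4aS)-1,2,5,5-tetramethyl-1,2,3,4,4a,5,6,7-octahydronaphthalen-1-yl]pentanoic acid | C[C@H](CC[C@@]1(C)C2=CCCC(C)(C)[C@@H]2CC[C@H]1C)CC(=O)O
F13 | step 13 | S-ethyl thioester of 20 | C[C@H](CC(C(=O)SCC)[C@@]1(C)C2=CCCC(C)(C)[C@@H]2CC[C@H]1C)CC(=O)OC(CO[Si](C)(C)C(C)(C)C)CO[Si](C)(C)C(C)(C)C
F14 | step 13 | C11 aldehyde corresponding to 20 | C[C@H](CC(C=O)[C@@]1(C)C2=CCCC(C)(C)[C@@H]2CC[C@H]1C)CC(=O)OC(CO[Si](C)(C)C(C)(C)C)CO[Si](C)(C)C(C)(C)C
F15 | step 6 | (3R,6S)-2-[(dimethylamino)methyl]-6-[4-(1,3-dioxolan-2-yl)-2-methylbutan-2-yl]-3-methylcyclohexan-1-one | C[C@@H]1CC[C@@H](C(C)(C)CCC2OCCO2)C(=O)C1CN(C)C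
F16 | step 6 | methiodide of F15 | C[C@@H]1CC[C@@H](C(C)(C)CCC2OCCO2)C(=O)C1C[N+](C)(C)C.[I-]
F17 | step 6 | (3R,6S)-6-[4-(1,3-dioxolan-2-yl)-2-methylbutan-2-yl]-3-methyl-2-methylidenecyclohexan-1-one | C[C@@H]1CC[C@@H](C(C)(C)CCC2OCCO2)C(=O)C1=C
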